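## Retrosynthetic overview

1. The dihydrofuran hemiketal ring (O7k–C3) is closed last and by itself: once the kaempferol 7-OH is free next to the C3 ketone of a 2,2-diarylchromane-3,4-dione it adds to it, and the only possible cis ring fusion copies the configuration of C2 onto C3.
2. The 3,4-dione comes from a 4-ethoxy-2H-chromene by two oxidations at C3 (enol-ether epoxidation, then alcohol oxidation).
3. Key disconnection: pyran ring C of the new chromane unit is cut at C2–C3 and at C4–C4a. Forward, this is a dehydrogenative cationic [4+2] cycloaddition between the O-aryl oxocarbenium ion C2=O1(+)–C8a=C4a and ethoxyacetylene (C3≡C4). The enabling feature is that C2 carries the ether oxygen O1 of phloroglucinol ring A plus two electron-rich aryl groups (the 4-oxyphenyl ring and kaempferol C8k), so its C–H is a hydride donor, and that C4a is ortho to O1 and ortho/para to two more ring oxygens.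
4. The cation precursor is a diarylmethyl aryl ether, made from a benzhydrol and 3,5-bis(benzyloxy)phenol; the benzhydrol comes from 8-magnesiated tetra-O-benzylkaempferol and 4-(benzyloxy)benzaldehyde.
5. Ring order: the kaempferol rings are bought intact; ring C (fused to ring A) is built in the key step; the dihydrofuran hemiketal ring forms last.

Key step: step 5

Remark on locants: O1, C2, C3, C4, C4a, C5–C8, C8a belong to the new chromane unit (ring A is its benzene ring, ring C its pyran ring); locants with the suffix k belong to the kaempferol unit. KBn stands for the 3,5,7-tris(benzyloxy)-2-[4-(benzyloxy)phenyl]-4-oxo-4H-chromen-8-yl group.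

Remark on handling: chromene 13 is kept cold and in the dark, because 2,2-diaryl-2H-chromenes can open reversibly (6π) to achiral quinoid forms.

Assumption: the sense of induction of the chiral acid in step 5 cannot be predicted with confidence; the first experiment settles which antipode is used.

## Route

Step 1
Reactants: 1 kaempferol
Product: 2 3,5,7-tris(benzyloxy)-2-[4-(benzyloxy)phenyl]-4H-chromen-4-one (tetra-O-benzylkaempferol)
Conditions: BnBr (6 equiv), K2CO3, DMF, 80 °C
Reagents that add atoms: benzyl bromide, BrCc1ccccc1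
Why: Williamson O-alkylation should cap all four hydroxyl groups, the hydrogen-bonded 5-OH being forced by excess reagent and heat.

Step 2
Reactants: 2 tetra-O-benzylkaempferol
Product: 3 3,5,7-tris(benzyloxy)-2-[4-(benzyloxy)phenyl]-8-iodo-4H-chromen-4-one
Conditions: NIS, TFA (cat.), MeCN/CH2Cl2, 0 °C → rt
Reagents that add atoms: N-iodosuccinimide, O=C1CCC(=O)N1I
Why: Electrophilic aromatic iodination of a 5,7-dialkoxyflavone should go to C8k, which is ortho to the 7-alkoxy group and the ring oxygen and less hindered than C6k between two benzyloxy groups.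

Step 3
Reactants: 3 8-iodo-tetra-O-benzylkaempferol; 4 4-(benzyloxy)benzaldehyde
Product: 6 rac-[4-(benzyloxy)phenyl](KBn)methanol, via arylmagnesium chloride 5 (not isolated)
Conditions: iPrMgCl·LiCl, THF, –40 °C; then 4, –40 → 0 °C; aq. NH4Cl
Reagents that add atoms: none
Why: Iodine–magnesium exchange with the turbo-Grignard reagent should outrun addition to the vinylogous-ester carbonyl at low temperature, and the aryl Grignard then adds to the aldehyde; the carbinol centre is racemic and is made planar in step 5.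

Step 4
Reactants: 6 benzhydrol; 7 3,5-bis(benzyloxy)phenol
Product: 9 rac-1,3-bis(benzyloxy)-5-{[4-(benzyloxy)phenyl](KBn)methoxy}benzene, via benzhydryl chloride 8 (not isolated)
Conditions: MsCl, Et3N, CH2Cl2, –20 → 0 °C; then 7, Cs2CO3, DMF, 0 °C → rt
Reagents that add atoms: none
Why: The electron-rich benzhydrol should give the chloride through its mesylate, and the caesium phenoxide in DMF should be O-alkylated in a Williamson-type substitution with SN1 character.

Step 5
Reactants: 9 diarylmethyl aryl ether; 10 ethoxyacetylene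
Product: 13 (2R)-5,7-bis(benzyloxy)-2-[4-(benzyloxy)phenyl]-4-ethoxy-2-(KBn)-2H-chromene, via O-aryl oxocarbenium ion 11 (not isolated), via ethoxyketenium ion 12 (not isolated)
Conditions: DDQ (1.05 equiv), 4 Å MS, CH2Cl2/toluene, 0 °C; then 3,3'-bis(2,4,6-triisopropylphenyl)-1,1'-binaphthyl-2,2'-diyl N-(trifluoromethanesulfonyl)phosphoramide (10 mol %, the antipode that furnishes (2R)-13), 10 (3 equiv), –60 → –30 °C, dark; Et3N
Reagents that add atoms: none
Why: Proposed new method: DDQ abstracts the doubly benzylic, oxygen-bound hydride at C2 to give the O-aryl oxocarbenium ion 11 (a cationic 2-oxadiene C2=O1–C8a=C4a), the strong chiral acid exchanges the hydroquinone anion for its own anion (DDQH2 precipitates), the CH terminus of ethoxyacetylene adds to C2 to give the ethoxy-stabilised ketenium ion 12, and C4a attacks the ketenium carbon C4 with loss of the ring proton, which returns the acid; overall this is a stepwise polar [4+2] cycloaddition. The closest known reaction types are the Povarov reaction and its oxygen analogue ([4+2] of aryl oxocarbenium ions with alkenes), DDQ-mediated cross-dehydrogenative coupling of benzylic ethers, Friedel–Crafts capture of ketenium and keteniminium ions from ynol ethers and ynamides, and chiral-phosphate-type counter-anion control of cations generated with DDQ. Only pyran ring C closes, by a 6-exo-dig Friedel–Crafts attack of C4a on the digonal carbon C4 (the C=O+ π bond is the one broken). The single new stereocentre C2 is set in the C2–C3 bond formation under control of the chiral counter-anion, which blocks one face of the planar cation. The step needs the alkyne to react through its CH terminus (secured by the ethoxy donor, which places the cation at C4), ring closure at C4a and not at the 4-benzyloxyphenyl ring or an ether oxygen (secured by the three oxygens ortho and para to C4a and a six-membered transition state; the two positions ortho to O1 are equivalent, so one regioisomer should result), and a slow achiral background path (low temperature, non-polar medium).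

Step 6
Reactants: 13 4-ethoxy-2H-chromene
Product: 15 (2R)-5,7-bis(benzyloxy)-2-[4-(benzyloxy)phenyl]-3-hydroxy-2-(KBn)chroman-4-one (both C3 epimers), via epoxy ether 14 (not isolated)
Conditions: DMDO, acetone/CH2Cl2, –40 °C, dark; then H2O, pH 7 buffer, THF, 0 °C
Reagents that add atoms: dimethyldioxirane, CC1(C)OO1; water, O
Why: In this Rubottom-type oxidation the electron-rich enol ether should be epoxidised far faster than the chromone double bond, and the epoxy ether should open with water to the α-hydroxy ketone under neutral conditions that avoid enolisation and ring opening; the C3 configuration does not matter because C3 becomes a ketone.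

Step 7
Reactants: 15 3-hydroxychroman-4-one
Product: 16 (2R)-5,7-bis(benzyloxy)-2-[4-(benzyloxy)phenyl]-2-(KBn)chromane-3,4-dione
Conditions: DMP, CH2Cl2, 0 °C → rt
Reagents that add atoms: none
Why: Dess–Martin oxidation of the secondary alcohol under non-basic conditions should give the non-enolisable 1,2-diketone without touching C2.

Step 8
Reactants: 16 hepta-O-benzyl 3,4-dione
Product: 18 target CNP0314633.1, the (2R,3S) cis-fused hemiketal, via free 3,4-dione 17 (not isolated)
Conditions: BCl3, C6HMe5, CH2Cl2, –78 °C; MeOH quench; aq. work-up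
Reagents that add atoms: none
Why: Lewis-acid debenzylation with pentamethylbenzene as cation scavenger should remove all seven aryl benzyl ethers without reducing the diketone or chromone, and the freed 7k-OH should then add to the C3 ketone in a 5-exo-trig hemiketalisation whose only possible cis fusion sets C3 as S from the R centre at C2.

## Compound list

1 | kaempferol | O=c1c(O)c(-c2ccc(O)cc2)oc2cc(O)cc(O)c12 | starting material
2 | 3,5,7-tris(benzyloxy)-2-[4-(benzyloxy)phenyl]-4H-chromen-4-one | O=c1c(OCc2ccccc2)c(-c2ccc(OCc3ccccc3)cc2)oc2cc(OCc3ccccc3)cc(OCc3ccccc3)c12 | intermediate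
3 | 3,5,7-tris(benzyloxy)-2-[4-(benzyloxy)phenyl]-8-iodo-4H-chromen-4-one | O=c1c(OCc2ccccc2)c(-c2ccc(OCc3ccccc3)cc2)oc2c(I)c(OCc3ccccc3)cc(OCc3ccccc3)c12 | intermediate
4 | 4-(benzyloxy)benzaldehyde | O=Cc1ccc(OCc2ccccc2)cc1 | starting material
5 | arylmagnesium chloride from 3 (8-chloromagnesio derivative, LiCl complex) | O=c1c(OCc2ccccc2)c(-c2ccc(OCc3ccccc3)cc2)oc2c([Mg]Cl)c(OCc3ccccc3)cc(OCc3ccccc3)c12 | intermediate
6 | rac-[4-(benzyloxy)phenyl](KBn)methanol | O=c1c(OCc2ccccc2)c(-c2ccc(OCc3ccccc3)cc2)oc2c(C(O)c3ccc(OCc4ccccc4)cc3)c(OCc3ccccc3)cc(OCc3ccccc3)c12 | intermediate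
7 | 3,5-bis(benzyloxy)phenol | Oc1cc(OCc2ccccc2)cc(OCc2ccccc2)c1 | starting material
8 | rac-8-{[4-(benzyloxy)phenyl](chloro)methyl}-3,5,7-tris(benzyloxy)-2-[4-(benzyloxy)phenyl]-4H-chromen-4-one | O=c1c(OCc2ccccc2)c(-c2ccc(OCc3ccccc3)cc2)oc2c(C(Cl)c3ccc(OCc4ccccc4)cc3)c(OCc3ccccc3)cc(OCc3ccccc3)c12 | intermediate
9 | rac-1,3-bis(benzyloxy)-5-{[4-(benzyloxy)phenyl](KBn)methoxy}benzene | O=c1c(OCc2ccccc2)c(-c2ccc(OCc3ccccc3)cc2)oc2c(C(Oc3cc(OCc4ccccc4)cc(OCc4ccccc4)c3)c3ccc(OCc4ccccc4)cc3)c(OCc3ccccc3)cc(OCc3ccccc3)c12 | intermediate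
10 | ethoxyacetylene (ethyl ethynyl ether) | C#COCC | starting material
11 | [4-(benzyloxy)phenyl][3,5-bis(benzyloxy)phenoxy](KBn)methylium ion (O-aryl oxocarbenium ion, paired first with the hydroquinone anion, then with the chiral anion) | O=c1c(OCc2ccccc2)c(-c2ccc(OCc3ccccc3)cc2)oc2c([C+](Oc3cc(OCc4ccccc4)cc(OCc4ccccc4)c3)c3ccc(OCc4ccccc4)cc3)c(OCc3ccccc3)cc(OCc3ccccc3)c12 | intermediate
12 | (R)-configured ethoxyketenium ion, [3-[4-(benzyloxy)phenyl]-3-[3,5-bis(benzyloxy)phenoxy]-3-(KBn)prop-1-en-1-ylidene](ethyl)oxonium | CC[O+]=C=C[C@@](Oc1cc(OCc2ccccc2)cc(OCc2ccccc2)c1)(c1ccc(OCc2ccccc2)cc1)c1c(OCc2ccccc2)cc(OCc2ccccc2)c2c(=O)c(OCc3ccccc3)c(-c3ccc(OCc4ccccc4)cc3)oc12 | intermediate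
13 | (2R)-5,7-bis(benzyloxy)-2-[4-(benzyloxy)phenyl]-4-ethoxy-2-(KBn)-2H-chromene | CCOC1=C[C@@](c2ccc(OCc3ccccc3)cc2)(c2c(OCc3ccccc3)cc(OCc3ccccc3)c3c(=O)c(OCc4ccccc4)c(-c4ccc(OCc5ccccc5)cc4)oc23)Oc2cc(OCc3ccccc3)cc(OCc3ccccc3)c12 | intermediate
14 | (2R)-5,7-bis(benzyloxy)-2-[4-(benzyloxy)phenyl]-3,4-epoxy-4-ethoxy-2-(KBn)chromane (epoxide face not defined) | CCOC12OC1[C@@](c1ccc(OCc3ccccc3)cc1)(c1c(OCc3ccccc3)cc(OCc3ccccc3)c3c(=O)c(OCc4ccccc4)c(-c4ccc(OCc5ccccc5)cc4)oc13)Oc1cc(OCc3ccccc3)cc(OCc3ccccc3)c12 | intermediate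
15 | (2R)-5,7-bis(benzyloxy)-2-[4-(benzyloxy)phenyl]-3-hydroxy-2-(KBn)chroman-4-one (both C3 epimers) | O=C1C(O)[C@@](c2ccc(OCc3ccccc3)cc2)(c2c(OCc3ccccc3)cc(OCc3ccccc3)c3c(=O)c(OCc4ccccc4)c(-c4ccc(OCc5ccccc5)cc4)oc23)Oc2cc(OCc3ccccc3)cc(OCc3ccccc3)c12 | intermediate
16 | (2R)-5,7-bis(benzyloxy)-2-[4-(benzyloxy)phenyl]-2-(KBn)chromane-3,4-dione | O=C1C(=O)[C@@](c2ccc(OCc3ccccc3)cc2)(c2c(OCc3ccccc3)cc(OCc3ccccc3)c3c(=O)c(OCc4ccccc4)c(-c4ccc(OCc5ccccc5)cc4)oc23)Oc2cc(OCc3ccccc3)cc(OCc3ccccc3)c12 | intermediate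
17 | (2R)-5,7-dihydroxy-2-(4-hydroxyphenyl)-2-[3,5,7-trihydroxy-2-(4-hydroxyphenyl)-4-oxo-4H-chromen-8-yl]chromane-3,4-dione | O=C1C(=O)[C@@](c2ccc(O)cc2)(c2c(O)cc(O)c3c(=O)c(O)c(-c4ccc(O)cc4)oc23)Oc2cc(O)cc(O)c12 | intermediate
18 | CNP0314633.1: (2R,3S)-3,5,7-trihydroxy-2-(4-hydroxyphenyl)chroman-4-one unit whose C2 is bonded to C8k and whose C3 is bonded through O7k to kaempferol (cis-fused dihydrofuran hemiketal) | O=C1c2c(O)cc(O)cc2O[C@]2(c3ccc(O)cc3)c3c(cc(O)c4c(=O)c(O)c(-c5ccc(O)cc5)oc34)O[C@]12O | target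

## Step count and risks

Total step count: 8. Longest linear sequence: 8 steps (1 → 18).

Steps most likely to fail:

Step 5 (proposed method). What may go wrong: DDQ may oxidise the trialkoxyaryl ring by electron transfer instead of abstracting the hydride at C2, the ynol ether may be consumed by the acid or by residual DDQ before the ring closes, and the achiral hydroquinone-anion ion pair may react in the background and erode facial discrimination at C2. The fallback uses known chemistry, sets out from 9 and comes back at 16. DDQ oxidation of 9 followed by tris(trimethylsiloxy)ethylene (oxidative Mukaiyama-type coupling of a benzylic ether with a silyl ketene acetal) should give the bis(trimethylsilyl) adduct F1, and aqueous work-up the racemic α-hydroxy acid F2. TFAA should close ring C by intramolecular Friedel–Crafts acylation at C4a to give the racemic 3-trifluoroacetoxychromanone F3, and aqueous NaHCO3 should cleave the trifluoroacetate to the racemic hydroxy ketone F4. DMP should give the racemic dione F5, and preparative chromatography on an amylose tris(3,5-dimethylphenylcarbamate) phase should separate 16 from its (2S)-enantiomer F6.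

Step 4. What may go wrong: chloride 8 may ionise and alkylate the phloroglucinol-type phenoxide at carbon (Friedel–Crafts path), or hydrolyse back to 6. The fallback sets out from 6 and comes back at 9: Mitsunobu etherification of 6 with 7 (PPh3, DIAD, toluene, 0 °C) under neutral conditions, in which the phenol is O-alkylated through the alkoxyphosphonium ion; no new compound arises (F0).

Step 8. What may go wrong: the Lewis acid may ionise the C2–O1 bond or leave the hindered 7k-benzyl ether uncleaved, so that the hemiketal does not close. The fallback sets out from 16 and comes back at 18: hydrogenolysis (H2, Pd(OH)2/C, EtOAc/MeOH, rt) should cleave the benzyl ethers reductively through the same free dione 17, which closes to 18; no new compound arises (F0).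

## Further compounds

F1 | step 5 | rac-trimethylsilyl 3-[4-(benzyloxy)phenyl]-3-[3,5-bis(benzyloxy)phenoxy]-3-(KBn)-2-(trimethylsilyloxy)propanoate (diastereomer mixture) | C[Si](C)(C)OC(=O)C(O[Si](C)(C)C)C(Oc1cc(OCc2ccccc2)cc(OCc2ccccc2)c1)(c1ccc(OCc2ccccc2)cc1)c1c(OCc2ccccc2)cc(OCc2ccccc2)c2c(=O)c(OCc3ccccc3)c(-c3ccc(OCc4ccccc4)cc3)oc12
F2 | step 5 | rac-3-[4-(benzyloxy)phenyl]-3-[3,5-bis(benzyloxy)phenoxy]-2-hydroxy-3-(KBn)propanoic acid (diastereomer mixture) | OC(=O)C(O)C(Oc1cc(OCc2ccccc2)cc(OCc2ccccc2)c1)(c1ccc(OCc2ccccc2)cc1)c1c(OCc2ccccc2)cc(OCc2ccccc2)c2c(=O)c(OCc3ccccc3)c(-c3ccc(OCc4ccccc4)cc3)oc12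
F3 | step 5 | rac-5,7-bis(benzyloxy)-2-[4-(benzyloxy)phenyl]-4-oxo-2-(KBn)chroman-3-yl trifluoroacetate (diastereomer mixture) | O=C1C(OC(=O)C(F)(F)F)C(c2ccc(OCc3ccccc3)cc2)(c2c(OCc3ccccc3)cc(OCc3ccccc3)c3c(=O)c(OCc4ccccc4)c(-c4ccc(OCc5ccccc5)cc4)oc23)Oc2cc(OCc3ccccc3)cc(OCc3ccccc3)c12
F4 | step 5 | rac-5,7-bis(benzyloxy)-2-[4-(benzyloxy)phenyl]-3-hydroxy-2-(KBn)chroman-4-one (racemic form of 15) | O=C1C(O)C(c2ccc(OCc3ccccc3)cc2)(c2c(OCc3ccccc3)cc(OCc3ccccc3)c3c(=O)c(OCc4ccccc4)c(-c4ccc(OCc5ccccc5)cc4)oc23)Oc2cc(OCc3ccccc3)cc(OCc3ccccc3)c12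
F5 | step 5 | rac-5,7-bis(benzyloxy)-2-[4-(benzyloxy)phenyl]-2-(KBn)chromane-3,4-dione (racemic form of 16) | O=C1C(=O)C(c2ccc(OCc3ccccc3)cc2)(c2c(OCc3ccccc3)cc(OCc3ccccc3)c3c(=O)c(OCc4ccccc4)c(-c4ccc(OCc5ccccc5)cc4)oc23)Oc2cc(OCc3ccccc3)cc(OCc3ccccc3)c12
F6 | step 5 | (2S)-5,7-bis(benzyloxy)-2-[4-(benzyloxy)phenyl]-2-(KBn)chromane-3,4-dione (enantiomer of 16, set aside) | O=C1C(=O)[C@](c2ccc(OCc3ccccc3)cc2)(c2c(OCc3ccccc3)cc(OCc3ccccc3)c3c(=O)c(OCc4ccccc4)c(-c4ccc(OCc5ccccc5)cc4)oc23)Oc2cc(OCc3ccccc3)cc(OCc3ccccc3)c12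
F0 | step 4 | none | none
F0 | step 8 | none | none
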